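**Plan**

1. Retrosynthetic cuts, in order: the two O-protecting groups; the C4–H bond (carbinol back to ketone); the O-methyl adjustments at O5 and O2'; C2–C3 of the pyranone ring (carbenoid C–H insertion); C3=N2 (diazo transfer); the C5'–prenyl bond (Stille); C4–C4a (Friedel–Crafts acylation of ring A); the C3–C4 chain bond (aldehyde homologation).
2. Enabling feature: C2 is an unsubstituted methylene on the aryl ether oxygen O1, so O1–C2 can start as one of the two equivalent ortho OCH3 groups of a 2,4,6-trimethoxybenzoyl ring A, while C3 lies between the C4 carbonyl and ring B and can carry a diazo group.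
3. Forward order: ring B arylacetic acid from a resorcylaldehyde, acylation of 1,3,5-trimethoxybenzene (ring A joined), prenylation, diazo transfer, then closure of the only new ring (the pyranone) in step 8.
4. During the insertion O2' carries a TBS group instead of methyl, because a 2'-OCH3 would offer the carbenoid a five-membered C–H insertion; O2' is methylated afterwards and the O5 methyl is removed by carbonyl-directed cleavage.
5. Stereochemistry: C3 is formed racemic and epimerisable; C3 and C4 are set together in step 13 by asymmetric transfer hydrogenation under dynamic kinetic resolution with RuCl[(R,R)-TsDPEN](p-cymene), which should give the 3,4-cis (3R,4R) alcohol.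

Key step: step 8

Remark: 5-bromo-2,4-dihydroxybenzaldehyde, 1,3,5-trimethoxybenzene and tributyl(3-methylbut-2-en-1-yl)stannane are taken as purchasable; chroman numbering (O1, C2, C3, C4) with primed locants for ring B is used throughout.

**Route**

Step 1
Reactants: 1 5-bromo-2,4-dihydroxybenzaldehyde
Product: 2 5-bromo-2-hydroxy-4-(pivaloyloxy)benzaldehyde
Conditions: PivCl (1.05 equiv), Et3N (1.1 equiv), CH2Cl2, −20 to 0 °C
Reagents that add atoms: pivaloyl chloride, CC(C)(C)C(=O)Cl
Why: Chemoselective O-acylation: the 4-OH is the free, more acidic phenol whereas the 2-OH is held in a hydrogen bond to the aldehyde, so one equivalent of acid chloride should esterify O4 only, marking the oxygen that ends as the free 4'-OH.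

Step 2
Reactants: 2 5-bromo-2-hydroxy-4-(pivaloyloxy)benzaldehyde
Product: 3 5-bromo-2-(tert-butyldimethylsilyloxy)-4-(pivaloyloxy)benzaldehyde
Conditions: TBSCl, imidazole, DMF, rt
Reagents that add atoms: tert-butyldimethylsilyl chloride, CC(C)(C)[Si](C)(C)Cl
Why: Imidazole-promoted silylation caps the chelated phenol with a group that has no C–H on the atom bound to oxygen, which is what the carbenoid step requires of the future O2' substituent.

Step 3
Reactants: 3 5-bromo-2-(tert-butyldimethylsilyloxy)-4-(pivaloyloxy)benzaldehyde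
Product: 5 2-bromo-5-(tert-butyldimethylsilyloxy)-4-(2-oxoethyl)phenyl pivalate, via methyl enol ether 4 (not isolated)
Conditions: Ph3P(CH2OMe)Cl (1.5 equiv), KOt-Bu (1.4 equiv), THF, 0 °C; add 3, −78 to 0 °C; then 2 M aq HCl, 40 °C
Reagents that add atoms: (methoxymethyl)triphenylphosphonium chloride, COC[P+](c1ccccc1)(c1ccccc1)c1ccccc1.[Cl-]; water, O
Why: Wittig methoxymethylenation followed by acid hydrolysis of the enol ether is the standard one-carbon homologation of an aryl aldehyde to an arylacetaldehyde; the preformed ylide leaves no free alkoxide to attack the pivalate, and the phenolic silyl ether tolerates brief dilute acid.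

Step 4
Reactants: 5 2-bromo-5-(tert-butyldimethylsilyloxy)-4-(2-oxoethyl)phenyl pivalate
Product: 6 2-[5-bromo-2-(tert-butyldimethylsilyloxy)-4-(pivaloyloxy)phenyl]acetic acid
Conditions: NaClO2, NaH2PO4, 2-methyl-2-butene, t-BuOH/H2O, 0 °C to rt
Reagents that add atoms: sodium chlorite, [Na+].[O-]Cl=O
Why: Pinnick oxidation converts the enolisable aldehyde into the acid under buffered conditions that leave the aryl bromide, ester and silyl ether alone, with 2-methyl-2-butene trapping the hypochlorous acid.

Step 5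
Reactants: 6 2-[5-bromo-2-(tert-butyldimethylsilyloxy)-4-(pivaloyloxy)phenyl]acetic acid; 7 1,3,5-trimethoxybenzene
Product: 9 2-[5-bromo-2-(tert-butyldimethylsilyloxy)-4-(pivaloyloxy)phenyl]-1-(2,4,6-trimethoxyphenyl)ethanone, via mixed trifluoroacetic anhydride 8 (not isolated)
Conditions: (CF3CO)2O (2 equiv), CH2Cl2, 0 °C; then 7 (2 equiv), 0 °C to rt
Reagents that add atoms: none
Why: Friedel–Crafts acylation through the mixed trifluoroacetic anhydride: 1,3,5-trimethoxybenzene is nucleophilic enough to be acylated without a metal Lewis acid, its three free positions are equivalent, and the ketone formed is deactivated against a second acylation.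

Step 6
Reactants: 9 2-[5-bromo-2-(tert-butyldimethylsilyloxy)-4-(pivaloyloxy)phenyl]-1-(2,4,6-trimethoxyphenyl)ethanone; 10 tributyl(3-methylbut-2-en-1-yl)stannane
Product: 11 2-[2-(tert-butyldimethylsilyloxy)-5-(3-methylbut-2-en-1-yl)-4-(pivaloyloxy)phenyl]-1-(2,4,6-trimethoxyphenyl)ethanone
Conditions: Pd(PPh3)4 (5 mol %), toluene, 100 °C, degassed
Reagents that add atoms: none
Why: Migita–Kosugi–Stille coupling of the aryl bromide under neutral conditions; reductive elimination from the less hindered primary terminus of the allylpalladium intermediate should give the linear prenyl group, and placing the step after the acidic steps protects the alkene.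

Step 7
Reactants: 11 2-[2-(tert-butyldimethylsilyloxy)-5-(3-methylbut-2-en-1-yl)-4-(pivaloyloxy)phenyl]-1-(2,4,6-trimethoxyphenyl)ethanone
Product: 12 2-diazo-2-[2-(tert-butyldimethylsilyloxy)-5-(3-methylbut-2-en-1-yl)-4-(pivaloyloxy)phenyl]-1-(2,4,6-trimethoxyphenyl)ethanone
Conditions: 4-acetamidobenzenesulfonyl azide (1.5 equiv), DBU (1.5 equiv), MeCN, 0 °C to rt
Reagents that add atoms: 4-acetamidobenzenesulfonyl azide, CC(=O)Nc1ccc(cc1)S(=O)(=O)N=[N+]=[N-]
Why: Regitz diazo transfer: DBU deprotonates the methylene flanked by the ketone and ring B and the enolate attacks the sulfonyl azide, a standard preparation of α-aryl-α-diazo ketones from deoxybenzoins.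

Step 8
Reactants: 12 2-diazo-2-[2-(tert-butyldimethylsilyloxy)-5-(3-methylbut-2-en-1-yl)-4-(pivaloyloxy)phenyl]-1-(2,4,6-trimethoxyphenyl)ethanone
Product: 13 racemic 3-[2-(tert-butyldimethylsilyloxy)-5-(3-methylbut-2-en-1-yl)-4-(pivaloyloxy)phenyl]-5,7-dimethoxychroman-4-one
Conditions: Rh2(O2CCPh3)4 (2 mol %), CH2Cl2, 40 °C, 12 added by syringe pump over 4 h (final 0.01 M)
Reagents that add atoms: none
Why: Proposed new method: loss of N2 from 12 at the dirhodium core gives an electrophilic aryl/acyl carbenoid at C3, which inserts through a three-centre transition state into a C–H bond of an ortho O-methyl group of ring A and so forms C2–C3; the closest known reactions are dirhodium-catalysed insertions next to ether oxygen in 2-alkoxyphenyl diazoketones (chroman-4-ones from O–CH2R groups) and in ortho-alkoxyaryl diazoacetates (dihydrobenzofurans). The pyranone ring closes by 1,6-insertion through a six-atom array (C3, C4, C4a, C8a, O1, C2), helped by the twist of the 2,6-disubstituted ring A out of the carbonyl plane, which holds a methoxy group over the carbenoid carbon. C3 is formed racemic and needs no control, since it is epimerisable and is fixed in step 13. The step needs insertion into a ring A methoxy group over three competitors: a five-membered insertion at the ring B ortho oxygen substituent is excluded because O2' carries TBS, which has no C–H on the atom bound to oxygen and only unactivated Si-methyl C–H bonds; oxonium ylide formation at a ring A methoxy oxygen should be reversible because methyl migrates poorly and is disfavoured by the bulky triphenylacetate ligands; the prenyl alkene cannot be reached intramolecularly and slow addition suppresses intermolecular reaction. The two ortho methoxy groups of ring A are equivalent, so either insertion gives 13, and the unused one becomes the C5 methoxy group.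

Step 9
Reactants: 13 racemic 3-[2-(tert-butyldimethylsilyloxy)-5-(3-methylbut-2-en-1-yl)-4-(pivaloyloxy)phenyl]-5,7-dimethoxychroman-4-one
Product: 14 racemic 3-[2-hydroxy-5-(3-methylbut-2-en-1-yl)-4-(pivaloyloxy)phenyl]-5,7-dimethoxychroman-4-one
Conditions: Bu4NF (TBAF, 1.2 equiv), AcOH (1.2 equiv), THF, 0 °C
Reagents that add atoms: none
Why: Fluoride cleavage of the aryl silyl ether, buffered with acetic acid so that no enolate or phenoxide persists that could open the pyranone ring by retro-oxa-Michael reaction; the aryl pivalate is untouched.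

Step 10
Reactants: 14 racemic 3-[2-hydroxy-5-(3-methylbut-2-en-1-yl)-4-(pivaloyloxy)phenyl]-5,7-dimethoxychroman-4-one
Product: 15 racemic 5,7-dimethoxy-3-[2-methoxy-5-(3-methylbut-2-en-1-yl)-4-(pivaloyloxy)phenyl]chroman-4-one
Conditions: Me3SiCHN2 (3 equiv), i-Pr2NEt (1.5 equiv), MeCN/MeOH (9:1), rt
Reagents that add atoms: trimethylsilyldiazomethane, C[Si](C)(C)C=[N+]=[N-]
Why: O-Methylation of the only free phenol by diazomethane released in situ from trimethylsilyldiazomethane and methanol, chosen over MeI with a strong base because the C3–H next to the ketone is acidic and could be C-methylated.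

Step 11
Reactants: 15 racemic 5,7-dimethoxy-3-[2-methoxy-5-(3-methylbut-2-en-1-yl)-4-(pivaloyloxy)phenyl]chroman-4-one
Product: 16 racemic 5-hydroxy-7-methoxy-3-[2-methoxy-5-(3-methylbut-2-en-1-yl)-4-(pivaloyloxy)phenyl]chroman-4-one
Conditions: MgI2·OEt2 (3 equiv), toluene/Et2O, 60 °C; then aq NH4Cl
Reagents that add atoms: none
Why: Chelation-controlled demethylation: MgI2 binds between the C4 carbonyl and the peri O5 oxygen and iodide removes only that methyl group, leaving the C7 and C2' methyl ethers, the pivalate and the prenyl group.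

Step 12
Reactants: 16 racemic 5-hydroxy-7-methoxy-3-[2-methoxy-5-(3-methylbut-2-en-1-yl)-4-(pivaloyloxy)phenyl]chroman-4-one
Product: 17 racemic 5-(tert-butyldimethylsilyloxy)-7-methoxy-3-[2-methoxy-5-(3-methylbut-2-en-1-yl)-4-(pivaloyloxy)phenyl]chroman-4-one
Conditions: TBSOTf (1.3 equiv), 2,6-lutidine (2 equiv), CH2Cl2, −78 to 0 °C
Reagents that add atoms: tert-butyldimethylsilyl trifluoromethanesulfonate, CC(C)(C)[Si](C)(C)OS(=O)(=O)C(F)(F)F
Why: Silylation of the hydrogen-bonded 5-OH with the silyl triflate and a hindered pyridine base breaks the chelate and removes the free phenol before the reduction; at low temperature enol silylation of the ketone should not compete.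

Step 13
Reactants: 17 racemic 5-(tert-butyldimethylsilyloxy)-7-methoxy-3-[2-methoxy-5-(3-methylbut-2-en-1-yl)-4-(pivaloyloxy)phenyl]chroman-4-one
Product: 18 (3R,4R)-5-(tert-butyldimethylsilyloxy)-7-methoxy-3-[2-methoxy-5-(3-methylbut-2-en-1-yl)-4-(pivaloyloxy)phenyl]chroman-4-ol (3,4-cis)
Conditions: RuCl[(R,R)-TsDPEN](p-cymene) (3 mol %), HCO2H/Et3N (1:1), EtOAc, 40 °C
Reagents that add atoms: none
Why: Noyori-type asymmetric transfer hydrogenation under dynamic kinetic resolution: Et3N epimerises C3 of 17 through the enol faster than reduction, the (R,R)-TsDPEN complex delivers hydride to the C4 face that gives the 4R carbinol (CH/π contact between the p-cymene ligand and ring A), and only the 3R ketone can take this hydride anti to ring B, so the 3,4-cis (3R,4R) alcohol should result, as known for isoflavanones; the amine-rich formate medium keeps the electron-rich benzylic alcohol from ionising.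

Step 14
Reactants: 18 (3R,4R)-5-(tert-butyldimethylsilyloxy)-7-methoxy-3-[2-methoxy-5-(3-methylbut-2-en-1-yl)-4-(pivaloyloxy)phenyl]chroman-4-ol
Product: 19 (3R,4R)-3-[4-hydroxy-2-methoxy-5-(3-methylbut-2-en-1-yl)phenyl]-7-methoxychromane-4,5-diol (3,4-cis), the target
Conditions: K2CO3 (3 equiv), MeOH, rt, argon; pH 7 phosphate buffer work-up
Reagents that add atoms: none
Why: Base-mediated methanolysis (transesterification of the aryl pivalate and cleavage of the phenolic silyl ether) frees both phenols without acid, which the electron-rich benzylic C4 alcohol and the prenyl group next to a phenol would not tolerate; neither stereocentre is epimerisable under these conditions.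

**Compound list**

1 | 5-bromo-2,4-dihydroxybenzaldehyde | O=Cc1cc(Br)c(O)cc1O | starting material
2 | 5-bromo-2-hydroxy-4-(pivaloyloxy)benzaldehyde | CC(C)(C)C(=O)Oc1cc(O)c(C=O)cc1Br | intermediate
3 | 5-bromo-2-(tert-butyldimethylsilyloxy)-4-(pivaloyloxy)benzaldehyde | CC(C)(C)C(=O)Oc1cc(O[Si](C)(C)C(C)(C)C)c(C=O)cc1Br | intermediate
4 | 2-bromo-5-(tert-butyldimethylsilyloxy)-4-(2-methoxyethenyl)phenyl pivalate (E/Z mixture, not isolated) | COC=Cc1cc(Br)c(OC(=O)C(C)(C)C)cc1O[Si](C)(C)C(C)(C)C | intermediate
5 | 2-bromo-5-(tert-butyldimethylsilyloxy)-4-(2-oxoethyl)phenyl pivalate | O=CCc1cc(Br)c(OC(=O)C(C)(C)C)cc1O[Si](C)(C)C(C)(C)C | intermediate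
6 | 2-[5-bromo-2-(tert-butyldimethylsilyloxy)-4-(pivaloyloxy)phenyl]acetic acid | OC(=O)Cc1cc(Br)c(OC(=O)C(C)(C)C)cc1O[Si](C)(C)C(C)(C)C | intermediate
7 | 1,3,5-trimethoxybenzene | COc1cc(OC)cc(OC)c1 | starting material
8 | 2-[5-bromo-2-(tert-butyldimethylsilyloxy)-4-(pivaloyloxy)phenyl]acetic trifluoroacetic anhydride (not isolated) | FC(F)(F)C(=O)OC(=O)Cc1cc(Br)c(OC(=O)C(C)(C)C)cc1O[Si](C)(C)C(C)(C)C | intermediate
9 | 2-[5-bromo-2-(tert-butyldimethylsilyloxy)-4-(pivaloyloxy)phenyl]-1-(2,4,6-trimethoxyphenyl)ethanone | COc1cc(OC)c(C(=O)Cc2cc(Br)c(OC(=O)C(C)(C)C)cc2O[Si](C)(C)C(C)(C)C)c(OC)c1 | intermediate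
10 | tributyl(3-methylbut-2-en-1-yl)stannane | CCCC[Sn](CCCC)(CCCC)CC=C(C)C | starting material
11 | 2-[2-(tert-butyldimethylsilyloxy)-5-(3-methylbut-2-en-1-yl)-4-(pivaloyloxy)phenyl]-1-(2,4,6-trimethoxyphenyl)ethanone | COc1cc(OC)c(C(=O)Cc2cc(CC=C(C)C)c(OC(=O)C(C)(C)C)cc2O[Si](C)(C)C(C)(C)C)c(OC)c1 | intermediate
12 | 2-diazo-2-[2-(tert-butyldimethylsilyloxy)-5-(3-methylbut-2-en-1-yl)-4-(pivaloyloxy)phenyl]-1-(2,4,6-trimethoxyphenyl)ethanone | COc1cc(OC)c(C(=O)C(=[N+]=[N-])c2cc(CC=C(C)C)c(OC(=O)C(C)(C)C)cc2O[Si](C)(C)C(C)(C)C)c(OC)c1 | intermediate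
13 | racemic 3-[2-(tert-butyldimethylsilyloxy)-5-(3-methylbut-2-en-1-yl)-4-(pivaloyloxy)phenyl]-5,7-dimethoxychroman-4-one | COc1cc(OC)c2c(c1)OCC(c1cc(CC=C(C)C)c(OC(=O)C(C)(C)C)cc1O[Si](C)(C)C(C)(C)C)C2=O | intermediate
14 | racemic 3-[2-hydroxy-5-(3-methylbut-2-en-1-yl)-4-(pivaloyloxy)phenyl]-5,7-dimethoxychroman-4-one | COc1cc(OC)c2c(c1)OCC(c1cc(CC=C(C)C)c(OC(=O)C(C)(C)C)cc1O)C2=O | intermediate
15 | racemic 5,7-dimethoxy-3-[2-methoxy-5-(3-methylbut-2-en-1-yl)-4-(pivaloyloxy)phenyl]chroman-4-one | COc1cc(OC)c2c(c1)OCC(c1cc(CC=C(C)C)c(OC(=O)C(C)(C)C)cc1OC)C2=O | intermediate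
16 | racemic 5-hydroxy-7-methoxy-3-[2-methoxy-5-(3-methylbut-2-en-1-yl)-4-(pivaloyloxy)phenyl]chroman-4-one | COc1cc(O)c2c(c1)OCC(c1cc(CC=C(C)C)c(OC(=O)C(C)(C)C)cc1OC)C2=O | intermediate
17 | racemic 5-(tert-butyldimethylsilyloxy)-7-methoxy-3-[2-methoxy-5-(3-methylbut-2-en-1-yl)-4-(pivaloyloxy)phenyl]chroman-4-one | COc1cc(O[Si](C)(C)C(C)(C)C)c2c(c1)OCC(c1cc(CC=C(C)C)c(OC(=O)C(C)(C)C)cc1OC)C2=O | intermediate
18 | (3R,4R)-5-(tert-butyldimethylsilyloxy)-7-methoxy-3-[2-methoxy-5-(3-methylbut-2-en-1-yl)-4-(pivaloyloxy)phenyl]chroman-4-ol | COc1cc(O[Si](C)(C)C(C)(C)C)c2c(c1)OC[C@@H](c1cc(CC=C(C)C)c(OC(=O)C(C)(C)C)cc1OC)[C@H]2O | intermediate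
19 | (3R,4R)-3-[4-hydroxy-2-methoxy-5-(3-methylbut-2-en-1-yl)phenyl]-7-methoxychromane-4,5-diol | COc1cc(O)c2c(c1)OC[C@@H](c1cc(CC=C(C)C)c(O)cc1OC)[C@H]2O | target

**Step count and risks**

Total step count: 14. Longest linear sequence: 14 steps (from 1; compounds 7 and 10 enter as purchased reagents).

Steps most likely to fail:

1. Step 8 (the proposed insertion). The carbenoid may be captured by the lone pair of a ring A methoxy oxygen and leave through a Stevens methyl shift or demethylation, or the primary C–H insertion may be so slow that Wolff rearrangement or carbene dimerisation takes over. Fallback by known chemistry, setting out from deoxybenzoin 11 and omitting the diazo transfer: MgI2·OEt2 removes one of the two equivalent ortho methyl groups next to the ketone and gives 1-(2-hydroxy-4,6-dimethoxyphenyl)-2-[2-(tert-butyldimethylsilyloxy)-5-(3-methylbut-2-en-1-yl)-4-(pivaloyloxy)phenyl]ethanone F1. Mannich reaction of F1 with dimethyl(methylidene)ammonium iodide and Et3N in MeCN gives the α-(dimethylaminomethyl) ketone F2, which on warming loses dimethylamine to the α-methylene ketone F3. Intramolecular oxa-Michael addition of the phenol of F3 closes the pyranone ring, and the route is rejoined at isoflavanone 13.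

2. Step 13. Hydride transfer to the hindered, electron-rich ketone may be slow relative to catalyst decay, C3 epimerisation may fail to outrun reduction and erode the diastereo- and enantioselectivity, or the benzylic alcohol may ionise in the formate medium. Fallback, setting out from ketone 17: LiBH(s-Bu)3 in THF at −78 °C should add hydride anti to ring B and give the racemic 3,4-cis alcohol F4. Resolution of F4 by preparative chromatography on a cellulose tris(3,5-dimethylphenylcarbamate) stationary phase delivers 18, where the route is rejoined. The unwanted (3S,4S) alcohol F5 is oxidised with Dess–Martin periodinane back to 17 and recycled.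

3. Step 5. Intramolecular capture of the activated acyl group by the ortho silyloxy oxygen (lactonisation with loss of the silyl group) or acid-induced desilylation may outrun the intermolecular acylation. Fallback, setting out from aldehyde 5 and bypassing acid 6: 2,4,6-trimethoxyphenyllithium F6, made from 7 and n-BuLi in THF at 0 °C, is added to 5 at −78 °C and gives the secondary alcohol 2-[5-bromo-2-(tert-butyldimethylsilyloxy)-4-(pivaloyloxy)phenyl]-1-(2,4,6-trimethoxyphenyl)ethanol F7. Oxidation of F7 with Dess–Martin periodinane gives ketone 9, where the route is rejoined.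

**Further compounds**

F1 | step 8 | 1-(2-hydroxy-4,6-dimethoxyphenyl)-2-[2-(tert-butyldimethylsilyloxy)-5-(3-methylbut-2-en-1-yl)-4-(pivaloyloxy)phenyl]ethanone | COc1cc(O)c(C(=O)Cc2cc(CC=C(C)C)c(OC(=O)C(C)(C)C)cc2O[Si](C)(C)C(C)(C)C)c(OC)c1
F2 | step 8 | racemic 3-(dimethylamino)-1-(2-hydroxy-4,6-dimethoxyphenyl)-2-[2-(tert-butyldimethylsilyloxy)-5-(3-methylbut-2-en-1-yl)-4-(pivaloyloxy)phenyl]propan-1-one | COc1cc(O)c(C(=O)C(CN(C)C)c2cc(CC=C(C)C)c(OC(=O)C(C)(C)C)cc2O[Si](C)(C)C(C)(C)C)c(OC)c1
F3 | step 8 | 1-(2-hydroxy-4,6-dimethoxyphenyl)-2-[2-(tert-butyldimethylsilyloxy)-5-(3-methylbut-2-en-1-yl)-4-(pivaloyloxy)phenyl]prop-2-en-1-one | COc1cc(O)c(C(=O)C(=C)c2cc(CC=C(C)C)c(OC(=O)C(C)(C)C)cc2O[Si](C)(C)C(C)(C)C)c(OC)c1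
F4 | step 13 | racemic 3,4-cis-5-(tert-butyldimethylsilyloxy)-7-methoxy-3-[2-methoxy-5-(3-methylbut-2-en-1-yl)-4-(pivaloyloxy)phenyl]chroman-4-ol (both enantiomers) | COc1cc(O[Si](C)(C)C(C)(C)C)c2c(c1)OC[C@@H](c1cc(CC=C(C)C)c(OC(=O)C(C)(C)C)cc1OC)[C@H]2O.COc1cc(O[Si](C)(C)C(C)(C)C)c2c(c1)OC[C@H](c1cc(CC=C(C)C)c(OC(=O)C(C)(C)C)cc1OC)[C@@H]2O
F5 | step 13 | (3S,4S)-5-(tert-butyldimethylsilyloxy)-7-methoxy-3-[2-methoxy-5-(3-methylbut-2-en-1-yl)-4-(pivaloyloxy)phenyl]chroman-4-ol | COc1cc(O[Si](C)(C)C(C)(C)C)c2c(c1)OC[C@H](c1cc(CC=C(C)C)c(OC(=O)C(C)(C)C)cc1OC)[C@@H]2O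
F6 | step 5 | 2,4,6-trimethoxyphenyllithium | [Li]c1c(OC)cc(OC)cc1OC
F7 | step 5 | racemic 2-[5-bromo-2-(tert-butyldimethylsilyloxy)-4-(pivaloyloxy)phenyl]-1-(2,4,6-trimethoxyphenyl)ethanol | COc1cc(OC)c(C(O)Cc2cc(Br)c(OC(=O)C(C)(C)C)cc2O[Si](C)(C)C(C)(C)C)c(OC)c1
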